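Each isoflavan C3 is a benzylic methine on ring B that carries the C4 methylene (benzylic to ring A) and the C2 oxymethylene. Both C3–C4 bonds are therefore disconnected to a ring A benzyl nucleophile and the γ-carbon of a ring B cinnamyl electrophile. A single two-directional copper-catalysed asymmetric allylic alkylation joins two benzyl Grignard units to a bis-(E)-cinnamyl bromide, sets both C3 centres and leaves two vinyl groups as latent C2. The precursor is the C2-symmetric bis(cinnamyl bromide) of a benzyl-protected 4,4'-oxybis(3-hydroxy-2-methoxyphenyl) core, whose 3-oxygen, flanked by methoxy and the ether bridge, is installed early by directed lithiation.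

Key step: step 12

Remark on the chemistry: ring B needs an oxygen at C3' between the C2' methoxy and the C4' ether oxygen, which a 2-methoxy-4-substituted benzaldehyde does not carry, so it is introduced in step 2; the Taniaphos enantiomer is assumed, by analogy with simple cinnamyl bromides, to be the one giving the (S)-configured branched centres, to be checked on a one-armed model (mirror-image ligand otherwise).

**Route**

Step 1
Reactants: 1 4-fluoro-2-methoxybenzaldehyde
Product: 2 2-(4-fluoro-2-methoxyphenyl)-1,3-dioxolane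
Conditions: HOCH2CH2OH, TsOH·H2O (cat.), toluene, reflux, Dean–Stark
Reagents that add atoms: ethylene glycol, OCCO
Why: Acid-catalysed acetalisation with azeotropic removal of water masks the aldehyde as a dioxolane that tolerates butyllithium in the next step.

Step 2
Reactants: 2 2-(4-fluoro-2-methoxyphenyl)-1,3-dioxolane
Product: 6 4-fluoro-3-hydroxy-2-methoxybenzaldehyde, via aryllithium 3 (not isolated), via aryltrimethoxyborate 4 (not isolated), via acetal phenol 5 (not isolated)
Conditions: n-BuLi, THF, −78 °C; B(OMe)3, −78 → 0 °C; 30% H2O2, aq. NaOH, 0 °C; Na2SO3; then 2 M HCl, THF, rt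
Reagents that add atoms: hydrogen peroxide, OO; water, O
Why: Directed ortho-metalation takes the ring proton flanked by fluorine and methoxy, the most acidic one, and borylation then peroxide oxidation converts the C–Li bond into the C3 hydroxyl, after which aqueous acid hydrolyses the acetal.

Step 3
Reactants: 6 4-fluoro-3-hydroxy-2-methoxybenzaldehyde
Product: 7 3-(benzyloxy)-4-fluoro-2-methoxybenzaldehyde
Conditions: BnBr, K2CO3, DMF, rt
Reagents that add atoms: benzyl bromide, BrCc1ccccc1
Why: Williamson etherification of the phenoxide gives the benzyl ether, which withstands every later step and leaves with the other benzyl groups in the final hydrogenolysis.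

Step 4
Reactants: 7 3-(benzyloxy)-4-fluoro-2-methoxybenzaldehyde
Product: 9 3-(benzyloxy)-4-hydroxy-2-methoxybenzaldehyde, via sulfonylethyl ether 8 (not isolated)
Conditions: MeSO2CH2CH2OH, NaH, DMF, 0 °C → rt; aq. HCl work-up
Reagents that add atoms: 2-(methylsulfonyl)ethanol, CS(=O)(=O)CCO
Why: Nucleophilic aromatic substitution of the fluoride para to the formyl group by the sulfonylethoxide, followed by E1cB loss of methyl vinyl sulfone, unveils the phenol without exposing the aldehyde to hydroxide.

Step 5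
Reactants: 7 3-(benzyloxy)-4-fluoro-2-methoxybenzaldehyde; 9 3-(benzyloxy)-4-hydroxy-2-methoxybenzaldehyde
Product: 10 4,4'-oxybis[3-(benzyloxy)-2-methoxybenzaldehyde]
Conditions: K2CO3, DMSO, 110 °C
Reagents that add atoms: none
Why: Nucleophilic aromatic substitution of the para-formyl-activated fluoride of 7 by the phenoxide of 9 forms the diaryl ether, and the identical substitution of both partners makes the core C2-symmetric.

Step 6
Reactants: 10 4,4'-oxybis[3-(benzyloxy)-2-methoxybenzaldehyde]
Product: 11 1,1'-[oxybis(3-(benzyloxy)-2-methoxy-4,1-phenylene)]di(prop-2-en-1-ol) (mixture of carbinol diastereomers)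
Conditions: CH2=CHMgBr (3 equiv), THF, −78 → 0 °C; aq. NH4Cl
Reagents that add atoms: vinylmagnesium bromide, C=C[Mg]Br
Why: Grignard 1,2-addition to both aldehydes gives the aryl vinyl carbinols, whose configuration is immaterial because the carbinol carbons become trigonal in the next step.

Step 7
Reactants: 11 1,1'-[oxybis(3-(benzyloxy)-2-methoxy-4,1-phenylene)]di(prop-2-en-1-ol)
Product: 12 1,1'-oxybis{2-(benzyloxy)-4-[(1E)-3-bromoprop-1-en-1-yl]-3-methoxybenzene} (bis-(E)-cinnamyl bromide)
Conditions: PBr3, Et2O, 0 °C; used promptly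
Reagents that add atoms: phosphorus tribromide, BrP(Br)Br
Why: Bromination with allylic transposition: ionisation of the bromophosphite to an allyl cation stabilised by the ortho-methoxy and para-aryloxy groups, then capture of bromide at the terminus, should give the conjugated, thermodynamically preferred (E)-cinnamyl bromide on both arms.

Step 8
Reactants: 13 4-(benzyloxy)-2-hydroxybenzaldehyde
Product: 14 4-(benzyloxy)-2-(methoxymethoxy)benzaldehyde
Conditions: MOMCl, i-Pr2NEt, CH2Cl2, 0 °C → rt
Reagents that add atoms: chloromethyl methyl ether, COCCl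
Why: O-Alkylation of the phenol gives the methoxymethyl acetal, which survives hydride, Grignard formation and the copper step and is later removed by mild acid without touching the benzyl ethers.

Step 9
Reactants: 14 4-(benzyloxy)-2-(methoxymethoxy)benzaldehyde
Product: 15 [4-(benzyloxy)-2-(methoxymethoxy)phenyl]methanol
Conditions: NaBH4, MeOH, 0 °C
Reagents that add atoms: none
Why: Borohydride reduction of the aldehyde gives the benzylic alcohol.

Step 10
Reactants: 15 [4-(benzyloxy)-2-(methoxymethoxy)phenyl]methanol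
Product: 17 4-(benzyloxy)-1-(chloromethyl)-2-(methoxymethoxy)benzene, via benzyl mesylate 16 (not isolated)
Conditions: MsCl, Et3N, CH2Cl2, 0 °C → rt; used at once
Reagents that add atoms: methanesulfonyl chloride, CS(=O)(=O)Cl
Why: Mesylation followed by in situ chloride displacement of the activated benzylic mesylate gives the chloride under basic conditions that spare the acid-labile acetal.

Step 11
Reactants: 17 4-(benzyloxy)-1-(chloromethyl)-2-(methoxymethoxy)benzene
Product: 18 [4-(benzyloxy)-2-(methoxymethoxy)benzyl]magnesium chloride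
Conditions: Mg turnings (I2-activated, 3 equiv), Et2O, 0 °C, slow addition; titrated and used directly
Reagents that add atoms: magnesium, [Mg]
Why: Grignard formation by insertion of magnesium into the benzylic C–Cl bond; slow addition to excess metal in cold ether suppresses Wurtz coupling.

Step 12
Reactants: 12 1,1'-oxybis{2-(benzyloxy)-4-[(1E)-3-bromoprop-1-en-1-yl]-3-methoxybenzene}; 18 [4-(benzyloxy)-2-(methoxymethoxy)benzyl]magnesium chloride (3 equiv)
Product: 19 1,1'-oxybis{2-(benzyloxy)-4-[(2S)-1-[4-(benzyloxy)-2-(methoxymethoxy)phenyl]but-3-en-2-yl]-3-methoxybenzene} ((S,S) bis-branched product)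
Conditions: CuBr·SMe2 (10 mol%), Taniaphos (C43H39FeNP2, 12 mol%), CH2Cl2, −78 °C, 18 in Et2O added slowly; MeOH then aq. NH4Cl
Reagents that add atoms: none
Why: The chiral CuBr–Taniaphos complex is transmetalated by 18 to a benzylcopper species that binds the alkene of each cinnamyl arm and adds oxidatively at the γ-carbon anti to bromide, giving a σ-allyl trivalent copper intermediate that undergoes reductive elimination faster than it isomerises to the α-bound form, so each C3–C4 bond forms with allylic transposition. This is the copper-catalysed asymmetric allylic alkylation of (E)-cinnamyl bromides with Grignard reagents. No ring is closed. Each new centre (the future C3 of either isoflavan, S at this stage because vinyl outranks the benzyl carbon) is set under catalyst control by the ferrocenyl diphosphine, which selects one enantioface of the alkene; the two arms react independently, so a wrong-sense event ends in a separable meso-type diastereomer and the C2-symmetric product should be enriched. The step needs branched over linear regioselectivity, which the bromide leaving group, the non-coordinating CH2Cl2 and slow low-temperature Grignard addition secure by keeping uncatalysed direct substitution slow, and it needs face selectivity, which the planar (E)-aryl alkene offers to the ligand although the ortho-methoxy group next to the reacting carbon may erode it.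

Step 13
Reactants: 19 (S,S) bis-branched product
Product: 21 (2R,2'R)-2,2'-[oxybis(3-(benzyloxy)-2-methoxy-4,1-phenylene)]bis{3-[4-(benzyloxy)-2-(methoxymethoxy)phenyl]propan-1-ol}, via bis-ozonide 20 (not isolated)
Conditions: O3, CH2Cl2, −78 °C (Sudan Red 7B end point); then NaBH4, MeOH, −78 °C → rt
Reagents that add atoms: ozone, [O-][O+]=O
Why: Ozonolysis of the two terminal vinyl groups and direct borohydride reduction of the ozonides gives the primary alcohols that are C2 without a free α-aryl aldehyde ever being present, so the benzylic centres should not epimerise; the descriptor changes from S to R only because hydroxymethyl outranks the aryl group.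

Step 14
Reactants: 21 (2R,2'R)-diol bis(methoxymethyl ether)
Product: 22 (2R,2'R)-2,2'-[oxybis(3-(benzyloxy)-2-methoxy-4,1-phenylene)]bis{3-[4-(benzyloxy)-2-hydroxyphenyl]propan-1-ol}
Conditions: conc. HCl (cat.), MeOH, 45 °C
Reagents that add atoms: none
Why: Acid-catalysed acetal cleavage (transacetalisation to methanol) frees the two ring A phenols while benzyl ethers, methyl ethers and the diaryl ether are inert.

Step 15
Reactants: 22 (2R,2'R)-bis(phenol) diol
Product: 23 (3R,3'R)-3,3'-[oxybis(3-(benzyloxy)-2-methoxy-4,1-phenylene)]bis[7-(benzyloxy)chroman]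
Conditions: PPh3, DIAD, THF (0.02 M), 0 °C → rt
Reagents that add atoms: none
Why: Twofold intramolecular Mitsunobu etherification closes each six-membered oxygen ring by 6-exo-tet attack of the phenol on the activated primary carbon C2, which leaves the adjacent C3 centre untouched.

Step 16
Reactants: 23 (3R,3'R)-tetrabenzyl bis-isoflavan
Product: 24 (3R,3'R)-3,3'-[oxybis(3-hydroxy-2-methoxy-4,1-phenylene)]bis(chroman-7-ol)
Conditions: H2 (1 atm), 10% Pd/C, EtOAc/MeOH, rt
Reagents that add atoms: none
Why: Catalytic hydrogenolysis cleaves the four benzyl ethers, while the aryl methyl ethers, the diaryl ether and the chroman C–O bonds, none of which is a benzylic C–O bond, remain.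

**Compound list**

1 | 4-fluoro-2-methoxybenzaldehyde | COc1cc(F)ccc1C=O | starting material
2 | 2-(4-fluoro-2-methoxyphenyl)-1,3-dioxolane | COc1cc(F)ccc1C1OCCO1 | intermediate
3 | [3-(1,3-dioxolan-2-yl)-6-fluoro-2-methoxyphenyl]lithium (not isolated) | COc1c([Li])c(F)ccc1C1OCCO1 | intermediate
4 | lithium [3-(1,3-dioxolan-2-yl)-6-fluoro-2-methoxyphenyl]trimethoxyborate (not isolated) | [Li+].COc1c([B-](OC)(OC)OC)c(F)ccc1C1OCCO1 | intermediate
5 | 3-(1,3-dioxolan-2-yl)-6-fluoro-2-methoxyphenol (not isolated) | COc1c(O)c(F)ccc1C1OCCO1 | intermediate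
6 | 4-fluoro-3-hydroxy-2-methoxybenzaldehyde | COc1c(O)c(F)ccc1C=O | intermediate
7 | 3-(benzyloxy)-4-fluoro-2-methoxybenzaldehyde | COc1c(OCc2ccccc2)c(F)ccc1C=O | intermediate
8 | 3-(benzyloxy)-2-methoxy-4-[2-(methylsulfonyl)ethoxy]benzaldehyde (not isolated) | COc1c(OCc2ccccc2)c(OCCS(C)(=O)=O)ccc1C=O | intermediate
9 | 3-(benzyloxy)-4-hydroxy-2-methoxybenzaldehyde | COc1c(OCc2ccccc2)c(O)ccc1C=O | intermediate
10 | 4,4'-oxybis[3-(benzyloxy)-2-methoxybenzaldehyde] | COc1c(C=O)ccc(Oc2ccc(C=O)c(OC)c2OCc2ccccc2)c1OCc1ccccc1 | intermediate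
11 | 1,1'-[oxybis(3-(benzyloxy)-2-methoxy-4,1-phenylene)]di(prop-2-en-1-ol), carbinol centres mixed | COc1c(C(O)C=C)ccc(Oc2ccc(C(O)C=C)c(OC)c2OCc2ccccc2)c1OCc1ccccc1 | intermediate
12 | 1,1'-oxybis{2-(benzyloxy)-4-[(1E)-3-bromoprop-1-en-1-yl]-3-methoxybenzene} | COc1c(/C=C/CBr)ccc(Oc2ccc(/C=C/CBr)c(OC)c2OCc2ccccc2)c1OCc1ccccc1 | intermediate
13 | 4-(benzyloxy)-2-hydroxybenzaldehyde | O=Cc1ccc(OCc2ccccc2)cc1O | starting material
14 | 4-(benzyloxy)-2-(methoxymethoxy)benzaldehyde | COCOc1cc(OCc2ccccc2)ccc1C=O | intermediate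
15 | [4-(benzyloxy)-2-(methoxymethoxy)phenyl]methanol | COCOc1cc(OCc2ccccc2)ccc1CO | intermediate
16 | 4-(benzyloxy)-2-(methoxymethoxy)benzyl methanesulfonate (not isolated) | COCOc1cc(OCc2ccccc2)ccc1COS(C)(=O)=O | intermediate
17 | 4-(benzyloxy)-1-(chloromethyl)-2-(methoxymethoxy)benzene | COCOc1cc(OCc2ccccc2)ccc1CCl | intermediate
18 | [4-(benzyloxy)-2-(methoxymethoxy)benzyl]magnesium chloride | Cl[Mg]Cc1ccc(OCc2ccccc2)cc1OCOC | intermediate
19 | 1,1'-oxybis{2-(benzyloxy)-4-[(2S)-1-[4-(benzyloxy)-2-(methoxymethoxy)phenyl]but-3-en-2-yl]-3-methoxybenzene} | COc1c([C@@H](Cc2ccc(OCc3ccccc3)cc2OCOC)C=C)ccc(Oc2ccc([C@@H](Cc3ccc(OCc4ccccc4)cc3OCOC)C=C)c(OC)c2OCc2ccccc2)c1OCc1ccccc1 | intermediate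
20 | bis(1,2,4-trioxolane) of 19, trioxolane carbons unassigned (not isolated) | COc1c([C@@H](Cc2ccc(OCc3ccccc3)cc2OCOC)C2OCOO2)ccc(Oc2ccc([C@@H](Cc3ccc(OCc4ccccc4)cc3OCOC)C3OCOO3)c(OC)c2OCc2ccccc2)c1OCc1ccccc1 | intermediate
21 | (2R,2'R)-2,2'-[oxybis(3-(benzyloxy)-2-methoxy-4,1-phenylene)]bis{3-[4-(benzyloxy)-2-(methoxymethoxy)phenyl]propan-1-ol} | COc1c([C@@H](Cc2ccc(OCc3ccccc3)cc2OCOC)CO)ccc(Oc2ccc([C@@H](Cc3ccc(OCc4ccccc4)cc3OCOC)CO)c(OC)c2OCc2ccccc2)c1OCc1ccccc1 | intermediate
22 | (2R,2'R)-2,2'-[oxybis(3-(benzyloxy)-2-methoxy-4,1-phenylene)]bis{3-[4-(benzyloxy)-2-hydroxyphenyl]propan-1-ol} | COc1c([C@@H](Cc2ccc(OCc3ccccc3)cc2O)CO)ccc(Oc2ccc([C@@H](Cc3ccc(OCc4ccccc4)cc3O)CO)c(OC)c2OCc2ccccc2)c1OCc1ccccc1 | intermediate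
23 | (3R,3'R)-3,3'-[oxybis(3-(benzyloxy)-2-methoxy-4,1-phenylene)]bis[7-(benzyloxy)chroman] | COc1c([C@@H]2COc3cc(OCc4ccccc4)ccc3C2)ccc(Oc2ccc([C@@H]3COc4cc(OCc5ccccc5)ccc4C3)c(OC)c2OCc2ccccc2)c1OCc1ccccc1 | intermediate
24 | (3R,3'R)-3,3'-[oxybis(3-hydroxy-2-methoxy-4,1-phenylene)]bis(chroman-7-ol) | COc1c([C@@H]2COc3cc(O)ccc3C2)ccc(Oc2ccc([C@@H]3COc4cc(O)ccc4C3)c(OC)c2O)c1O | target

**Count**

Total steps: 16. Longest linear sequence: 12 steps (steps 1–7 and 12–16, from 1); the Grignard branch (steps 8–11) joins at step 12.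

**Steps most likely to fail**

Step 12. Direct (linear) substitution may compete with γ-attack, or facial selectivity may be poor because the ortho-methoxy group crowds the reacting carbon. The fallback sets the centres by substrate-controlled chirality transfer and starts from dialdehyde 10:
- Claisen–Schmidt condensation with acetone (aq. NaOH) should give the bis-(E)-enone F1.
- Corey–Bakshi–Shibata reduction ((S)-Me-CBS oxazaborolidine, catecholborane, toluene, −78 °C) should give the (R,R)-bis(allylic alcohol) F2, the styryl arm acting as the large group.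
- Esterification with picolinic acid (DCC, DMAP, CH2Cl2) gives the bis-picolinate F3.
- Anti-selective SN2' substitution with 18 and CuBr·SMe2 (THF/Et2O, −40 → 0 °C) follows, in which the magnesium-chelated picolinate leaves from the face opposite the incoming benzyl group. It should transfer each carbinol configuration to the benzylic carbon and give the (S,S)-bis-(E)-propenyl compound F4.
- Ozonolysis through the bis-ozonide F5 with NaBH4 work-up, as in step 13, cleaves the propenyl groups and returns to the route at diol 21.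

Step 13. Ozone may over-oxidise the electron-rich alkoxyarenes and benzyl ethers, or the aldehyde oxidation level may lose configuration at the α-aryl carbon. The fallback splits the cleavage into milder stages and starts from 19:
- Dihydroxylation with OsO4 (cat.) and NMO in acetone/H2O should give the bis(1,2-diol) F6.
- NaIO4 in THF/pH 7 buffer at 0 °C gives the bis(α-aryl aldehyde) F7, which is not stored.
- NaBH4 added to the same cold mixture reduces it, returning to the route at 21.

Step 7. Ionisation may give mixtures of regioisomeric bromides or Friedel–Crafts oligomerisation of the electron-rich allyl cation. The fallback builds the E-alkene by olefination and starts from 10: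
- Horner–Wadsworth–Emmons reaction (triethyl phosphonoacetate, LiCl, DBU, MeCN) gives the bis-(E)-cinnamate F8.
- Reduction with i-Bu2AlH (CH2Cl2, −78 °C) gives the bis-(E)-cinnamyl alcohol F9.
- PBr3 (Et2O, 0 °C) then displaces directly at the primary allylic carbon, returning to the route at 12.

Further compounds
F1 | step 12 | (3E,3'E)-4,4'-[oxybis(3-(benzyloxy)-2-methoxy-4,1-phenylene)]bis(but-3-en-2-one) | COc1c(/C=C/C(C)=O)ccc(Oc2ccc(/C=C/C(C)=O)c(OC)c2OCc2ccccc2)c1OCc1ccccc1
F2 | step 12 | (2R,2'R,3E,3'E)-4,4'-[oxybis(3-(benzyloxy)-2-methoxy-4,1-phenylene)]bis(but-3-en-2-ol) | COc1c(/C=C/[C@@H](C)O)ccc(Oc2ccc(/C=C/[C@@H](C)O)c(OC)c2OCc2ccccc2)c1OCc1ccccc1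
F3 | step 12 | bis(pyridine-2-carboxylate) of F2, (R,R) | COc1c(/C=C/[C@@H](C)OC(=O)c2ccccn2)ccc(Oc2ccc(/C=C/[C@@H](C)OC(=O)c3ccccn3)c(OC)c2OCc2ccccc2)c1OCc1ccccc1
F4 | step 12 | 1,1'-oxybis{2-(benzyloxy)-4-[(2S,3E)-1-[4-(benzyloxy)-2-(methoxymethoxy)phenyl]pent-3-en-2-yl]-3-methoxybenzene} | COc1c([C@@H](Cc2ccc(OCc3ccccc3)cc2OCOC)/C=C/C)ccc(Oc2ccc([C@@H](Cc3ccc(OCc4ccccc4)cc3OCOC)/C=C/C)c(OC)c2OCc2ccccc2)c1OCc1ccccc1
F5 | step 12 | bis(5-methyl-1,2,4-trioxolane) of F4, trioxolane carbons unassigned | COc1c([C@@H](Cc2ccc(OCc3ccccc3)cc2OCOC)C2OC(C)OO2)ccc(Oc2ccc([C@@H](Cc3ccc(OCc4ccccc4)cc3OCOC)C3OC(C)OO3)c(OC)c2OCc2ccccc2)c1OCc1ccccc1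
F6 | step 13 | bis(1,2-diol) of 19, benzylic centres R, carbinol centres mixed | COc1c([C@@H](Cc2ccc(OCc3ccccc3)cc2OCOC)C(O)CO)ccc(Oc2ccc([C@@H](Cc3ccc(OCc4ccccc4)cc3OCOC)C(O)CO)c(OC)c2OCc2ccccc2)c1OCc1ccccc1
F7 | step 13 | (2R,2'R)-2,2'-[oxybis(3-(benzyloxy)-2-methoxy-4,1-phenylene)]bis{3-[4-(benzyloxy)-2-(methoxymethoxy)phenyl]propanal} | COc1c([C@@H](Cc2ccc(OCc3ccccc3)cc2OCOC)C=O)ccc(Oc2ccc([C@@H](Cc3ccc(OCc4ccccc4)cc3OCOC)C=O)c(OC)c2OCc2ccccc2)c1OCc1ccccc1
F8 | step 7 | diethyl (2E,2'E)-3,3'-[oxybis(3-(benzyloxy)-2-methoxy-4,1-phenylene)]bis(prop-2-enoate) | COc1c(/C=C/C(=O)OCC)ccc(Oc2ccc(/C=C/C(=O)OCC)c(OC)c2OCc2ccccc2)c1OCc1ccccc1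
F9 | step 7 | (2E,2'E)-3,3'-[oxybis(3-(benzyloxy)-2-methoxy-4,1-phenylene)]bis(prop-2-en-1-ol) | COc1c(/C=C/CO)ccc(Oc2ccc(/C=C/CO)c(OC)c2OCc2ccccc2)c1OCc1ccccc1
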